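**Retrosynthetic overview**

1. Torilin ⇒ diol 26 (C11 acetate and C8 angelate put on last) ⇒ tricyclic siloxane 23/24, in which a Ph2Si–O bridge joins C8 to the C11 oxygen (C1 equilibration, Tamao–Fleming oxidation and hydrogenation lie in between).
2. Key disconnection: C9–C10 and C7–C8 of the seven-membered ring, made together by a rhodium-catalysed intramolecular [5+2] cycloaddition of vinylcyclopropane 20 (C7=C6–C5 with cyclopropane C5–C1–C10) and a silicon-tethered ethyne (C8≡C9).
3. Enabling feature: the cyclopropane C1–C5–C10 is fused to the five-membered ring C1–C2–C3–C4–C5 (a bicyclo[3.1.0]hexane) and carries the E-alkene C6=C7 on C5, so only the exo bond C5–C10 can open to a fused rhodacycle; the C11–O–Si tether brings C8 to C7.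
4. Bicyclo[3.1.0]hexan-3-one 13 ⇒ PtCl2 cycloisomerisation of hydroxy-enyne 11 ⇒ Still–Wittig [2,3] rearrangement (sets C4 and the C5=C10 geometry) ⇒ CBS-derived allylic alcohol 3.
5. Ring order: cyclopentane plus cyclopropane (step 9); seven-membered ring plus temporary oxasilacycle, with the cyclopropane consumed (step 16); oxasilacycle removed (step 19).

Key step: step 16

Remark: guaiane numbering of the target is used for all intermediates (C1 ring-fusion CH, C3 ketone, C4=C5, C7 bearing C11, C8 bearing oxygen, C10 bearing methyl C14, C15 on C4). α/β refer to the drawing with the five-membered ring on the left and C1 at the upper ring fusion; in this frame torilin is 1β-H, 7α-H, 8α-H, 10α-H, that is (1R,7S,8R,10S).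

Assumption: the natural C1 configuration (C2 trans to C14, both pseudo-equatorial) is the more stable one at the γ-position of the cyclopentenone; step 20 depends on this.

Assumption: (E)-pent-3-en-2-one, angelic acid, Bu3SnCH2OH, Bu3SnCH2I, Ph2SiCl2 and HC≡CMgBr are purchased.

**Route**

Step 1
Reactants: 1 (E)-pent-3-en-2-one
Product: 2 (Z)-3-iodopent-3-en-2-one
Conditions: I2, K2CO3, DMAP (cat.), THF/H2O, rt
Reagents that add atoms: iodine, II
Why: α-Iodination of an enone (conjugate addition of DMAP, iodination of the enolate, elimination) should give the α-iodoenone with the C15 methyl still trans to the acetyl group, which fixes the C4=C5 geometry needed in step 6.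

Step 2
Reactants: 2 (Z)-3-iodopent-3-en-2-one
Product: 3 (2S,3Z)-3-iodopent-3-en-2-ol
Conditions: (R)-Me-CBS (10 mol %), BH3·SMe2, THF, −30 °C
Reagents that add atoms: none
Why: Corey–Bakshi–Shibata reduction, in which the α-iodoalkenyl group acts as the large substituent, so that the (R)-oxazaborolidine should deliver hydride to the face that gives the (S)-carbinol at C10.

Step 3
Reactants: 3 (2S,3Z)-3-iodopent-3-en-2-ol
Product: 4 (2S,3E)-3-(hydroxymethyl)pent-3-en-2-ol
Conditions: Bu3SnCH2OH, Pd(PPh3)4 (5 mol %), 1,4-dioxane, 90 °C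
Reagents that add atoms: (tributylstannyl)methanol, OC[Sn](CCCC)(CCCC)CCCC
Why: Stille coupling of the alkenyl iodide with the hydroxymethyl stannane should install C6 with retention of the alkene geometry and without touching the carbinol centre.

Step 4
Reactants: 4 (2S,3E)-3-(hydroxymethyl)pent-3-en-2-ol
Product: 5 (2S,3E)-3-[(tert-butyldiphenylsilyloxy)methyl]pent-3-en-2-ol
Conditions: TBDPSCl, imidazole, CH2Cl2, 0 °C
Reagents that add atoms: tert-butyl(chloro)diphenylsilane, CC(C)(C)[Si](Cl)(c1ccccc1)c1ccccc1
Why: Silylation with the bulky chlorosilane should take the primary hydroxyl only, and this silyl group is chosen because it resists oxygen-to-oxygen migration under the basic conditions of step 5.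

Step 5
Reactants: 5 (2S,3E)-3-[(tert-butyldiphenylsilyloxy)methyl]pent-3-en-2-ol
Product: 7 tributyl({[(2S,3E)-3-[(tert-butyldiphenylsilyloxy)methyl]pent-3-en-2-yl]oxy}methyl)stannane, via potassium alkoxide 6 (not isolated)
Conditions: KH, THF, 0 °C; then Bu3SnCH2I, rt
Reagents that add atoms: tributyl(iodomethyl)stannane, CCCC[Sn](CI)(CCCC)CCCC
Why: Williamson etherification of the potassium alkoxide with the primary iodide should give the α-stannyl ether needed for the Still variant of the Wittig rearrangement, with the C10 centre untouched.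

Step 6
Reactants: 7 tributyl({[(2S,3E)-3-[(tert-butyldiphenylsilyloxy)methyl]pent-3-en-2-yl]oxy}methyl)stannane
Product: 9 (2S,3E)-3-[(tert-butyldiphenylsilyloxy)methyl]-2-methylpent-3-en-1-ol (C14 methyl cis to C4), via lithiomethyl ether 8 (not isolated)
Conditions: n-BuLi, THF, −78 °C
Reagents that add atoms: none
Why: Tin–lithium exchange should give the unstabilised α-alkoxy carbanion, which undergoes the suprafacial [2,3]-Wittig rearrangement (Still–Mitra variant); the substituent on C5 forces the C14 methyl into the pseudoaxial position of the envelope transition state, so that the new C5=C10 bond forms with C14 cis to C4 and the C10 configuration is transferred to C4 (S).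

Step 7
Reactants: 9 (2S,3E)-3-[(tert-butyldiphenylsilyloxy)methyl]-2-methylpent-3-en-1-ol
Product: 10 (2S,3E)-3-[(tert-butyldiphenylsilyloxy)methyl]-2-methylpent-3-enal
Conditions: DMP, NaHCO3, CH2Cl2, 0 °C, used crude
Reagents that add atoms: none
Why: Dess–Martin oxidation under buffered, base-free conditions should give the α-branched β,γ-unsaturated aldehyde without epimerisation at C4 or migration of the alkene.

Step 8
Reactants: 10 (2S,3E)-3-[(tert-butyldiphenylsilyloxy)methyl]-2-methylpent-3-enal
Product: 11 (4S,5E)-5-[(tert-butyldiphenylsilyloxy)methyl]-4-methylhept-5-en-1-yn-3-ol (both C3 epimers)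
Conditions: HC≡CMgBr, THF, −78 to 0 °C
Reagents that add atoms: ethynylmagnesium bromide, C#C[Mg]Br
Why: Grignard addition at low temperature should outrun enolisation of the aldehyde, and the C3 configuration need not be controlled because C3 becomes the carbonyl carbon in step 9.

Step 9
Reactants: 11 (4S,5E)-5-[(tert-butyldiphenylsilyloxy)methyl]-4-methylhept-5-en-1-yn-3-ol
Product: 13 1-[(tert-butyldiphenylsilyloxy)methyl]-2,6-dimethylbicyclo[3.1.0]hexan-3-one (6-methyl endo, 2-methyl trans to C6; bicyclo C1/C2/C5/C6 are guaiane C5/C4/C1/C10), via enol 12 (not isolated)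
Conditions: PtCl2 (5 mol %), toluene, 80 °C
Reagents that add atoms: none
Why: Platinum-catalysed cycloisomerisation of a 5-en-1-yn-3-ol, in which attack of the C5=C10 alkene on the PtCl2-bound alkyne should give a cyclopropyl platinum carbene at C2 and a 1,2-shift of the carbinol hydrogen followed by loss of the metal gives the enol and then the C3 ketone; the cyclopropanation is stereospecific (C14 stays cis to C4, hence endo) and allylic 1,3-strain between C14 and the C4 substituents should make the alkyne add anti to the C15 methyl, which sets C1, C5 and C10 from C4.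

Step 10
Reactants: 13 1-[(tert-butyldiphenylsilyloxy)methyl]-2,6-dimethylbicyclo[3.1.0]hexan-3-one
Product: 14 ethylene ketal of 13 (spiro-1,3-dioxolane at C3)
Conditions: (TMSOCH2)2, TMSOTf (5 mol %), CH2Cl2, −78 to −20 °C
Reagents that add atoms: 1,2-bis(trimethylsilyloxy)ethane, C[Si](C)(C)OCCO[Si](C)(C)C
Why: Ketalisation with the bis-silyl glycol under TMSOTf catalysis is aprotic and cold, so it should mask C3 for the methyllithium step without epimerising C4 or opening the cyclopropane.

Step 11
Reactants: 14 ethylene ketal of 13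
Product: 15 [3,3-(ethylenedioxy)-2,6-dimethylbicyclo[3.1.0]hexan-1-yl]methanol (stereochemistry as 13)
Conditions: Bu4NF, THF, rt
Reagents that add atoms: none
Why: Fluoride-mediated desilylation should free the primary C6 hydroxyl and leave the ketal and the cyclopropane untouched.

Step 12
Reactants: 15 [3,3-(ethylenedioxy)-2,6-dimethylbicyclo[3.1.0]hexan-1-yl]methanol
Product: 16 3,3-(ethylenedioxy)-2,6-dimethylbicyclo[3.1.0]hexane-1-carbaldehyde
Conditions: DMP, CH2Cl2, rt
Reagents that add atoms: none
Why: Dess–Martin oxidation of the neopentyl-type primary alcohol should give an aldehyde that cannot enolise because C5 is quaternary.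

Step 13
Reactants: 16 3,3-(ethylenedioxy)-2,6-dimethylbicyclo[3.1.0]hexane-1-carbaldehyde
Product: 17 ethyl (E)-3-[3,3-(ethylenedioxy)-2,6-dimethylbicyclo[3.1.0]hexan-1-yl]prop-2-enoate
Conditions: (EtO)2P(O)CH2CO2Et, NaH, THF, 0 °C to rt
Reagents that add atoms: triethyl phosphonoacetate, CCOC(=O)CP(=O)(OCC)OCC
Why: Horner–Wadsworth–Emmons olefination with the stabilised phosphonate anion should give the E-enoate, and this C6=C7 geometry later decides the configuration at C7.

Step 14
Reactants: 17 ethyl (E)-3-[3,3-(ethylenedioxy)-2,6-dimethylbicyclo[3.1.0]hexan-1-yl]prop-2-enoate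
Product: 18 (E)-4-[3,3-(ethylenedioxy)-2,6-dimethylbicyclo[3.1.0]hexan-1-yl]-2-methylbut-3-en-2-ol
Conditions: MeLi (3.5 equiv), THF, −78 to 0 °C
Reagents that add atoms: methyllithium, [Li]C
Why: Double 1,2-addition of methyllithium to the ester should give the tertiary carbinol C11, while the ketal keeps C3 out of reach.

Step 15
Reactants: 18 (E)-4-[3,3-(ethylenedioxy)-2,6-dimethylbicyclo[3.1.0]hexan-1-yl]-2-methylbut-3-en-2-ol
Product: 20 ethynyl(diphenyl)silyl ether of 18, via chlorosilyl ether 19 (not isolated)
Conditions: Ph2SiCl2, Et3N, DMAP (cat.), CH2Cl2, 0 °C to rt; then HC≡CMgBr, THF, 0 °C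
Reagents that add atoms: dichloro(diphenyl)silane, Cl[Si](Cl)(c1ccccc1)c1ccccc1; ethynylmagnesium bromide, C#C[Mg]Br
Why: Silylation of the tertiary alcohol with the dichlorosilane (as in the making of tert-alkoxydiphenylsilyl chlorides) followed by displacement of the remaining chloride by the acetylide should install the three-atom C11–O–Si tether that carries C8≡C9.

Step 16
Reactants: 20 ethynyl(diphenyl)silyl ether of 18
Product: 21 3,3-(ethylenedioxy)guaia-5,8-diene with C8 and the C11 oxygen bridged by SiPh2 (2,2-diphenyl-1,2-oxasilole ring), 1α-H, 7α-H, 10β-methyl, C4 as in 20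
Conditions: [Rh(CO)2Cl]2 (5 mol %), ClCH2CH2Cl, 80 °C, 0.02 M
Reagents that add atoms: none
Why: [Rh(CO)2Cl]2 should coordinate the C6=C7 alkene and insert, with retention at C10, into the cyclopropane bond C5–C10 that overlaps with it, giving a π-allyl/σ-alkyl rhodacycle of trivalent rhodium; migratory insertion of the tethered ethyne into the Rh–C7 bond and C9–C10 reductive elimination (again with retention) complete a formal [5+2] cycloaddition and return monovalent rhodium. The closest known reaction type is the rhodium-catalysed intramolecular [5+2] cycloaddition of alkyne-tethered vinylcyclopropanes, including 2-substituted cyclopropanes in which the substituted bond is cleaved; here a silyl ether replaces the usual ether or malonate tether and a silylalkyne is the two-carbon partner. The five-membered oxasilole closes in the alkyne insertion (5-exo with respect to the tether, C7–C8 bond) and the seven-membered ring closes in the reductive elimination (C9–C10 bond), while the cyclopropane is consumed. C7 is the only new stereocentre: the ethyne is delivered to the alkene face on which rhodium and C10 sit, so the E geometry (C11 outside) and the endo C14 methyl (trans to the alkenyl group) place C11, C14 and C2 on one face, that is 7α-H with 10β-methyl and 1α-H. The step needs cleavage of C5–C10 and not of the ring-fusion bond C1–C5, which the bicyclo[3.1.0]hexane secures because opening C1–C5 would force the allyl terminus C5 to a bridgehead of a bridged rhodacycle, and it needs C8 (not C9) at C7, which the C11–O–Si tether enforces.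

Step 17
Reactants: 21 bridged 3,3-(ethylenedioxy)guaia-5,8-diene
Product: 23 guaia-4,8-dien-3-one with the C8–SiPh2–O–C11 bridge, 1α-H, 7α-H, 10β-methyl, via β,γ-unsaturated ketone 22 (not isolated)
Conditions: PPTS, acetone/H2O (10:1), 50 °C; then DBU, CH2Cl2, rt
Reagents that add atoms: water, O
Why: Acid-catalysed transketalisation should free the C3 ketone while the tert-alkoxydiphenylsilyl ether survives, and DBU then moves the C5=C6 bond into conjugation through the dienolate (protonation at C6) to give the tetrasubstituted enone.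

Step 18
Reactants: 23 bridged guaia-4,8-dien-3-one
Product: 24 guai-4-en-3-one with cis-fused 2,2-diphenyl-1,2-oxasilolane (silicon β on C8, 8α-H), 1α-H, 7α-H, 10β-methyl
Conditions: H2 (1 atm), Pt/C (5 wt % Pt), EtOAc, rt
Reagents that add atoms: none
Why: Heterogeneous hydrogenation should reduce the trisubstituted alkenylsilane much faster than the tetrasubstituted conjugated C4=C5 bond, and hydrogen should add from the α-face, where only the pseudoaxial hydrogens on C7 and C10 project while ring carbons C6, C5 and C1 cover the β-face, so that the oxasilolane becomes cis-fused with silicon β on C8; platinum is chosen over palladium to limit double-bond migration toward C10.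

Step 19
Reactants: 24 cis-fused oxasilolane
Product: 25 8β,11-dihydroxy-1αH-guai-4-en-3-one (7α-H, 10β-methyl)
Conditions: H2O2 (30 %), KF, KHCO3, THF/MeOH (1:1), 50 °C
Reagents that add atoms: hydrogen peroxide, OO
Why: Tamao–Fleming oxidation of the strained alkoxysilane should replace the C8–Si bond by C8–OH with retention and free the C11 hydroxyl, while the tetrasubstituted enone should resist the buffered peroxide.

Step 20
Reactants: 25 8β,11-dihydroxy-1αH-guai-4-en-3-one
Product: 26 8β,11-dihydroxy-1βH-guai-4-en-3-one (7α-H, 10β-methyl)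
Conditions: NaOMe (0.3 equiv), MeOH, 40 °C
Reagents that add atoms: none
Why: Base-mediated epimerisation at the γ-carbon C1 through the cyclopentadienolate (the process known from the equilibration of 6-substituted 4-en-3-one steroids) should funnel the material into the isomer in which C2 and C14 are trans and both pseudo-equatorial, which is the natural 1β-H configuration; any remaining 1α-H epimer is separated and resubmitted.

Step 21
Reactants: 26 8β,11-dihydroxy-1βH-guai-4-en-3-one; 27 angelic acid
Product: 29 8β-angeloyloxy-11-hydroxy-1βH-guai-4-en-3-one, via mixed anhydride 28 (not isolated)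
Conditions: 27, 2,4,6-trichlorobenzoyl chloride, Et3N, toluene, rt; then 26, toluene, 80 °C
Reagents that add atoms: none
Why: Mixed-anhydride esterification (Yamaguchi type) at the less hindered angeloyl carbonyl should acylate the secondary C8 hydroxyl and leave the tertiary C11 hydroxyl, and the absence of a nucleophilic catalyst should keep the Z geometry of the angelate.

Step 22
Reactants: 29 8β-angeloyloxy-11-hydroxy-1βH-guai-4-en-3-one
Product: 30 torilin
Conditions: Ac2O, Sc(OTf)3 (5 mol %), MeCN, −20 °C
Reagents that add atoms: acetic anhydride, CC(=O)OC(C)=O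
Why: Lewis-acid-catalysed acetylation with Sc(OTf)3 at low temperature should esterify the hindered tertiary alcohol without base, so that neither elimination nor isomerisation of the angelate to the tiglate is expected.

**Compound list**

1 | (E)-pent-3-en-2-one | C/C=C/C(C)=O | starting material
2 | (Z)-3-iodopent-3-en-2-one | CC(=O)/C(I)=C/C | intermediate
3 | (2S,3Z)-3-iodopent-3-en-2-ol | C[C@H](O)/C(I)=C/C | intermediate
4 | (2S,3E)-3-(hydroxymethyl)pent-3-en-2-ol | C[C@H](O)/C(CO)=C/C | intermediate
5 | (2S,3E)-3-[(tert-butyldiphenylsilyloxy)methyl]pent-3-en-2-ol | C[C@H](O)/C(CO[Si](c1ccccc1)(c1ccccc1)C(C)(C)C)=C/C | intermediate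
6 | potassium alkoxide of 5 | C[C@H]([O-])/C(CO[Si](c1ccccc1)(c1ccccc1)C(C)(C)C)=C/C.[K+] | intermediate (not isolated)
7 | tributylstannylmethyl ether of 5 | C[C@H](OC[Sn](CCCC)(CCCC)CCCC)/C(CO[Si](c1ccccc1)(c1ccccc1)C(C)(C)C)=C/C | intermediate
8 | lithiomethyl ether of 5 | C[C@H](OC[Li])/C(CO[Si](c1ccccc1)(c1ccccc1)C(C)(C)C)=C/C | intermediate (not isolated)
9 | (2S,3E)-3-[(tert-butyldiphenylsilyloxy)methyl]-2-methylpent-3-en-1-ol | OC[C@@H](C)/C(CO[Si](c1ccccc1)(c1ccccc1)C(C)(C)C)=C\C | intermediate
10 | (2S,3E)-3-[(tert-butyldiphenylsilyloxy)methyl]-2-methylpent-3-enal | O=C[C@@H](C)/C(CO[Si](c1ccccc1)(c1ccccc1)C(C)(C)C)=C\C | intermediate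
11 | (4S,5E)-5-[(tert-butyldiphenylsilyloxy)methyl]-4-methylhept-5-en-1-yn-3-ol, both C3 epimers | C#CC(O)[C@@H](C)/C(CO[Si](c1ccccc1)(c1ccccc1)C(C)(C)C)=C\C | intermediate
12 | 1-[(tert-butyldiphenylsilyloxy)methyl]-2,6-dimethylbicyclo[3.1.0]hex-3-en-3-ol (enol of 13) | C[C@@H]1[C@@H]2C=C(O)[C@@H](C)[C@]12CO[Si](c1ccccc1)(c1ccccc1)C(C)(C)C | intermediate (not isolated)
13 | 1-[(tert-butyldiphenylsilyloxy)methyl]-2,6-dimethylbicyclo[3.1.0]hexan-3-one (6-methyl endo, 2-methyl trans to C6) | C[C@@H]1[C@@H]2CC(=O)[C@@H](C)[C@]12CO[Si](c1ccccc1)(c1ccccc1)C(C)(C)C | intermediate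
14 | ethylene ketal of 13 | C[C@@H]1[C@@H]2CC3(OCCO3)[C@@H](C)[C@]12CO[Si](c1ccccc1)(c1ccccc1)C(C)(C)C | intermediate
15 | [3,3-(ethylenedioxy)-2,6-dimethylbicyclo[3.1.0]hexan-1-yl]methanol | C[C@@H]1[C@@H]2CC3(OCCO3)[C@@H](C)[C@]12CO | intermediate
16 | 3,3-(ethylenedioxy)-2,6-dimethylbicyclo[3.1.0]hexane-1-carbaldehyde | C[C@@H]1[C@@H]2CC3(OCCO3)[C@@H](C)[C@]12C=O | intermediate
17 | ethyl (E)-3-[3,3-(ethylenedioxy)-2,6-dimethylbicyclo[3.1.0]hexan-1-yl]prop-2-enoate | C[C@@H]1[C@@H]2CC3(OCCO3)[C@@H](C)[C@]12/C=C/C(=O)OCC | intermediate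
18 | (E)-4-[3,3-(ethylenedioxy)-2,6-dimethylbicyclo[3.1.0]hexan-1-yl]-2-methylbut-3-en-2-ol | C[C@@H]1[C@@H]2CC3(OCCO3)[C@@H](C)[C@]12/C=C/C(C)(C)O | intermediate
19 | chloro(diphenyl)silyl ether of 18 | C[C@@H]1[C@@H]2CC3(OCCO3)[C@@H](C)[C@]12/C=C/C(C)(C)O[Si](Cl)(c1ccccc1)c1ccccc1 | intermediate (not isolated)
20 | ethynyl(diphenyl)silyl ether of 18 | C[C@@H]1[C@@H]2CC3(OCCO3)[C@@H](C)[C@]12/C=C/C(C)(C)O[Si](C#C)(c1ccccc1)c1ccccc1 | intermediate
21 | 3,3-(ethylenedioxy)guaia-5,8-diene with C8–SiPh2–O–C11 bridge, 1α-H, 7α-H, 10β-methyl | O4[Si](c5ccccc5)(c5ccccc5)C1=C[C@H](C)[C@@H]2CC3(OCCO3)[C@@H](C)C2=C[C@@H]1C4(C)C | intermediate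
22 | guaia-5,8-dien-3-one with C8–SiPh2–O–C11 bridge | O3[Si](c4ccccc4)(c4ccccc4)C1=C[C@H](C)[C@@H]2CC(=O)[C@@H](C)C2=C[C@@H]1C3(C)C | intermediate (not isolated)
23 | guaia-4,8-dien-3-one with C8–SiPh2–O–C11 bridge, 1α-H, 7α-H, 10β-methyl | O3[Si](c4ccccc4)(c4ccccc4)C1=C[C@H](C)[C@@H]2CC(=O)C(C)=C2C[C@@H]1C3(C)C | intermediate
24 | guai-4-en-3-one with cis-fused 2,2-diphenyl-1,2-oxasilolane (C8–Si β), 1α-H | O3[Si](c4ccccc4)(c4ccccc4)[C@@H]1C[C@H](C)[C@@H]2CC(=O)C(C)=C2C[C@@H]1C3(C)C | intermediate
25 | 8β,11-dihydroxy-1αH-guai-4-en-3-one | O[C@@H]1C[C@H](C)[C@@H]2CC(=O)C(C)=C2C[C@@H]1C(C)(C)O | intermediate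
26 | 8β,11-dihydroxy-1βH-guai-4-en-3-one | O[C@@H]1C[C@H](C)[C@H]2CC(=O)C(C)=C2C[C@@H]1C(C)(C)O | intermediate
27 | angelic acid, (Z)-2-methylbut-2-enoic acid | C/C=C(/C)C(=O)O | starting material
28 | angelic 2,4,6-trichlorobenzoic anhydride | C/C=C(/C)C(=O)OC(=O)c1c(Cl)cc(Cl)cc1Cl | intermediate (not isolated)
29 | 8β-angeloyloxy-11-hydroxy-1βH-guai-4-en-3-one | C/C=C(/C)C(=O)O[C@@H]1C[C@H](C)[C@H]2CC(=O)C(C)=C2C[C@@H]1C(C)(C)O | intermediate
30 | torilin | C/C=C(/C)C(=O)O[C@@H]1C[C@H](C)[C@H]2CC(=O)C(C)=C2C[C@@H]1C(C)(C)OC(C)=O | target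

**Step count and risks**

Total step count: 22. Longest linear sequence: 22 steps (1 to 30; 27 is purchased).

Steps most likely to fail:

Step 16. The terminal ethynylsilane may be consumed by alkyne oligomerisation or vinylidene formation before the hindered C6=C7 alkene, which sits between two quaternary carbons, is engaged by rhodium. The fallback changes the two-carbon partner to an alkene. It sets out from 18, which is silylated with chloro(diphenyl)vinylsilane (Et3N, DMAP, CH2Cl2) to the vinyl(diphenyl)silyl ether F1. A rhodium-catalysed intramolecular vinylcyclopropane–alkene [5+2] cycloaddition (RhCl(PPh3)3, AgOTf, toluene, 110 °C) should then give the cis-fused saturated oxasilolane F2, with C8 already set (8α-H) by the tether. The conditions of step 17 convert F2 into 24, where the route is rejoined and step 18 is no longer needed.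

Step 20. The equilibrium at C1 may be only weakly biased in the flexible diol, or the diol may be diverted by reversible oxa-Michael addition of the C8 or C11 alkoxide to C5. The fallback moves the equilibration to the rigid tricycle, which has no free hydroxyl and whose cis-fused oxasilolane holds C7 and C8 in place. It sets out from 24, which is equilibrated with DBU in toluene at 80 °C to the 1β-H siloxane F3. Tamao–Fleming oxidation as in step 19 then gives 26 directly, where the route is rejoined.

Step 18. Double-bond migration from C8=C9 toward C10 on the metal surface would scramble C10, and the enone may be reduced in competition. The fallback sets C8 by hydride reduction instead of hydrogenation. It sets out from 23, whose alkenylsiloxane is oxidised under Tamao–Fleming conditions (KF, KHCO3, H2O2) to the C8 ketone F4, a β-hydroxy ketone. Reduction of the saturated ketone with NaBH4 in MeOH/CH2Cl2 at −78 °C, conditions that leave conjugated enones, should occur from the α-face, anti to the bulky C7 substituent, and give 25, where the route is rejoined.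

Further compounds
F1 | step 16 | vinyl(diphenyl)silyl ether of 18 | C[C@@H]1[C@@H]2CC3(OCCO3)[C@@H](C)[C@]12/C=C/C(C)(C)O[Si](C=C)(c1ccccc1)c1ccccc1
F2 | step 16 | 3,3-(ethylenedioxy)guai-5-ene with cis-fused 2,2-diphenyl-1,2-oxasilolane (C8–Si β), 1α-H | O4[Si](c5ccccc5)(c5ccccc5)[C@@H]1C[C@H](C)[C@@H]2CC3(OCCO3)[C@@H](C)C2=C[C@@H]1C4(C)C
F3 | step 20 | guai-4-en-3-one with cis-fused 2,2-diphenyl-1,2-oxasilolane (C8–Si β), 1β-H | O3[Si](c4ccccc4)(c4ccccc4)[C@@H]1C[C@H](C)[C@H]2CC(=O)C(C)=C2C[C@@H]1C3(C)C
F4 | step 18 | 11-hydroxy-1αH-guai-4-ene-3,8-dione | O=C1C[C@H](C)[C@@H]2CC(=O)C(C)=C2C[C@@H]1C(C)(C)O
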